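The data were generated by integration for substances that don't exist, and the scatter is random.

At the last reading, 7.5 h, product in Thursday's flask stands at 28.6% of the starting material charged. This yield, called here the through-share, is read as the chance that one molecule of starting material has reached product by then rather than some other end.

| flask | starting material | reagent | product | time |
|---|---|---|---|---|
| Thursday's | 0.200 M | 0.200 M |  |  |
| Friday's | 0.100 M | 0.100 M |  |  |
| Monday's | 0.200 M | 0.600 M |  |  |
| Tuesday's | 0.400 M | 0.200 M |  |  |
| Saturday's | 0.200 M | 0.200 M | 0.0600 M | 7.5 h |

- Thursday's run (time / h: [product] / M): 1.2: 0.0385; 2.5: 0.0490; 3.8: 0.0522; 5.0: 0.0555; 6.2: 0.0551; 7.5: 0.0573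
- Friday's run (time / h: [product] / M): 1.2: 0.0080; 2.5: 0.0106; 3.8: 0.0128; 5.0: 0.0140; 6.2: 0.0145; 7.5: 0.0164
- Monday's run (time / h: [product] / M): 1.2: 0.1494; 2.5: 0.1543; 3.8: 0.1542; 5.0: 0.1555; 6.2: 0.1547; 7.5: 0.1551
- Tuesday's run (time / h: [product] / M): 1.2: 0.0532; 2.5: 0.0641; 3.8: 0.0688; 5.0: 0.0709; 6.2: 0.0722; 7.5: 0.0731

(standard deviation of a reading: 6 × 10⁻⁴ M)

- Overall: starting material + reagent -> product.
- Constant volume, constant temperature.
- An order is taken over about fifteen percent of the charge, up and down.
- A share of product counts the product that was charged too.

1. order of the initial rate in [starting material], near the charge of the Thursday's run, the rate being that where two percent of its starting material are product (one fixed amount of product, the same in the runs compared)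
2. order of the initial rate in [reagent], near the charge of the Thursday's run, the rate being that where two percent of its starting material are product
3. product in the Saturday's run at 7.5 h, as a share of the starting material charged

The through-share at the last reading is 16.4% in Friday's flask, 18.3% in Tuesday's and 77.5% in Monday's. So, at Thursday's starting material, it rises with more reagent, and at Thursday's reagent, doubling the starting material lowers it. Reversal of the overall equation would hold product over starting material times reagent, both taken from the balance, at one value. The last readings give 2.81 /M for Thursday's flask and 7.76 /M for Monday's, so the reckoning takes a fork instead: one road through reagent, another that crowding with starting material favours. If charged product touches neither road, Saturday's flask, with Thursday's charge, adds the same through-share to its charged 30.0%, which gives 58.6% at 7.5 h. The orders belong to an earlier moment, since 19.2% is already product at Thursday's first reading, so this reckoning offers no hand figure for them.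

The weak link is the idle charged product. Between 1.2 h and 2.5 h Tuesday's flask passes the amount of product at which Thursday's flask creeps, with about 71.3% of the reagent left in each. Yet Tuesday's flask gains 11.6 times as fast as Thursday's did from 5.0 h on, a rough reading given the scatter, which is more than the 2.00 times Thursday's starting material that Tuesday's flask was charged with. A brake set by product does not show in that comparison, so 58.6% stands.

The forecast, reading the flattening as “reversal or product inhibition rather than dying catalyst”, gave orders of 1 and 2.7 and a share of 42%, below this reckoning.

The flask gives orders of 1.0 and 2.2 and a share of 58.8%.

    starting material + 2 reagent → product + reagent (10.66 /M²/h)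
    starting material → decomposed substrate (0.1310 /h)
    2 starting material → homo dimer (4.140 /M/h)

Saturday's flask made 28.8% of its charge on top of what was charged, against Thursday's through-share of 28.6%; at its start a molecule of starting material had a chance of 19.3% of taking the reagent step and 74.8% of the homo dimer step. In Monday's flask the reagent step's chance at the start was 68.2%.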